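The target is disconnected at C4–C5 and C9–C10 (labdane numbering), back to an acyclic (3R)-3,4-epoxy polyene that carries a phenylsulfonyl group on C7. The sulfone first joins two geraniol-derived halves by carbanion alkylation. In the key step it ends a Cp2TiCl-triggered radical cascade: ring A closes, the C10 radical then closes ring B onto C9, and the C8 radical expels the sulfonyl group. The step exploits the C7=C8 alkene of ring B next to C9–H and quaternary C10: it places that alkene regiospecifically, sets C5, C9 and C10 from the epoxide, and funnels both C7 epimers into one product. C3 is then inverted by oxidation and hindered-hydride reduction.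

Key step: step 9

Remark: C1–C20 are labdane numbers and are used also for the acyclic precursors (the oxirane carbons are C3 and C4, the sulfonyl carbon is C7). The target is the (3S,5S,9R,10S) compound with an axial C3 oxygen, so the cascade is run in the (3R) series and C3 is inverted afterwards.

Step 1
Reactants: 1 geraniol; 2 (3S)-3-methylpentanoic acid
Product: 3 geranyl (3S)-3-methylpentanoate
Conditions: DCC, DMAP (cat.), CH2Cl2, 0 °C to rt
Reagents that add atoms: none
Why: Steglich esterification of the primary allylic alcohol; the stereocenter of 2 is β to the carboxyl group and cannot epimerize.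

Step 2
Reactants: 3 geranyl (3S)-3-methylpentanoate
Product: 4 (2E,6E)-8-hydroxy-3,7-dimethylocta-2,6-dien-1-yl (3S)-3-methylpentanoate
Conditions: SeO2 (0.1 equiv), t-BuOOH (3 equiv), salicylic acid (cat.), CH2Cl2, 0 °C to rt
Reagents that add atoms: tert-butyl hydroperoxide, CC(C)(C)OO (net oxygen source; the oxygen is relayed through catalytic SeO2, O=[Se]=O)
Why: Riley-type allylic oxidation (ene reaction, then [2,3]-sigmatropic shift) is selective for the (E)-methyl group of the electron-rich distal alkene, because the other alkene is deactivated by the allylic ester, and it keeps the (E)-geometry.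

Step 3
Reactants: 4 (2E,6E)-8-hydroxy-3,7-dimethylocta-2,6-dien-1-yl (3S)-3-methylpentanoate
Product: 5 (2E,6E)-8-bromo-3,7-dimethylocta-2,6-dien-1-yl (3S)-3-methylpentanoate
Conditions: CBr4, PPh3, CH2Cl2, −20 °C
Reagents that add atoms: carbon tetrabromide, BrC(Br)(Br)Br
Why: Appel bromination; SN2 displacement at the primary allylic carbon keeps both alkene geometries.

Step 4
Reactants: 5 (2E,6E)-8-bromo-3,7-dimethylocta-2,6-dien-1-yl (3S)-3-methylpentanoate
Product: 6 (2E,6E)-3,7-dimethyl-8-(phenylsulfonyl)octa-2,6-dien-1-yl (3S)-3-methylpentanoate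
Conditions: NaSO2Ph, DMF, rt
Reagents that add atoms: sodium benzenesulfinate, [Na+].[O-]S(=O)c1ccccc1
Why: S-alkylation of the ambident sulfinate by the soft allylic bromide (SN2) gives the allylic sulfone whose α-carbon will become C7.

Step 5
Reactants: 7 geranyl acetate
Product: 8 (2E)-5-[(2R)-3,3-dimethyloxiran-2-yl]-3-methylpent-2-en-1-yl acetate
Conditions: D-fructose-derived Shi ketone (0.3 equiv), KHSO5 (as Oxone), K2CO3, Bu4NHSO4, MeCN/CH2(OMe)2/aq. Na2B4O7 buffer, 0 °C
Reagents that add atoms: potassium peroxymonosulfate KHSO5, [K+].[O-]S(=O)(=O)OO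
Why: Shi asymmetric epoxidation: the chiral dioxirane attacks only the electron-rich distal alkene (the other is deactivated by the allylic acetate) through a spiro transition state, and the D-fructose-derived ketone should deliver the (R)-epoxide, which fixes the later C3.

Step 6
Reactants: 8 (2E)-5-[(2R)-3,3-dimethyloxiran-2-yl]-3-methylpent-2-en-1-yl acetate
Product: 9 (2E)-5-[(2R)-3,3-dimethyloxiran-2-yl]-3-methylpent-2-en-1-ol
Conditions: K2CO3 (0.2 equiv), MeOH, 0 °C
Reagents that add atoms: none
Why: Base-catalysed transesterification removes the acetate; the trisubstituted epoxide is stable to carbonate in methanol at 0 °C.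

Step 7
Reactants: 9 (2E)-5-[(2R)-3,3-dimethyloxiran-2-yl]-3-methylpent-2-en-1-ol
Product: 11 (3R)-3-[(3E)-5-bromo-3-methylpent-3-en-1-yl]-2,2-dimethyloxirane, via epoxygeranyl mesylate 10 (not isolated)
Conditions: MsCl, Et3N, THF, −40 °C; then LiBr, THF, −40 to 0 °C
Reagents that add atoms: lithium bromide, [Li+].[Br-] (bromine of 11); methanesulfonyl chloride, CS(=O)(=O)Cl (mesyl group of 10 only)
Why: Mesylation and in situ SN2 displacement by bromide at the primary allylic carbon under non-acidic conditions leave the epoxide and the (E)-alkene intact; the bromide is used at once.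

Step 8
Reactants: 6 (2E,6E)-3,7-dimethyl-8-(phenylsulfonyl)octa-2,6-dien-1-yl (3S)-3-methylpentanoate; 11 (3R)-3-[(3E)-5-bromo-3-methylpent-3-en-1-yl]-2,2-dimethyloxirane
Product: 12 (2E,6E,10E)-13-[(2R)-3,3-dimethyloxiran-2-yl]-3,7,11-trimethyl-8-(phenylsulfonyl)trideca-2,6,10-trien-1-yl (3S)-3-methylpentanoate (both epimers at the sulfonyl carbon)
Conditions: KN(SiMe3)2 (1.05 equiv), THF/DMPU, −78 °C; then 11, −78 to −40 °C
Reagents that add atoms: none
Why: Alkylation of an α-sulfonyl carbanion: the allylic sulfone (pKa about 22) is deprotonated selectively beside the ester (pKa about 30) and attacks the allylic bromide by SN2 at its α-carbon, forming the C6–C7 bond; the new C7 stereocenter is not controlled and need not be, since step 9 destroys it.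

Step 9
Reactants: 12 (2E,6E,10E)-13-[(2R)-3,3-dimethyloxiran-2-yl]-3,7,11-trimethyl-8-(phenylsulfonyl)trideca-2,6,10-trien-1-yl (3S)-3-methylpentanoate
Product: 13 (3R,5S,9R,10S)-3-hydroxylabda-7,13E-dien-15-yl (3S)-3-methylpentanoate (3-OH equatorial, cis to the C10 methyl)
Conditions: Cp2TiCl2 (2.5 equiv), Mn dust (8 equiv), THF, rt; the resulting Cp2TiCl solution added slowly to 12 (0.01 M in THF); then dilute aq. HCl, 0 °C
Reagents that add atoms: none
Why: Proposed new method: Cp2TiCl (trivalent titanium) opens the epoxide homolytically to the tertiary C4 radical, which closes ring A by 6-endo-trig attack on C5 and then ring B by 6-endo-trig attack of the tertiary C10 radical on C9; the C8 radical so formed (or its Cp2Ti(Cl)–C8 adduct) loses the C7 sulfonyl group by β-elimination, reasoned to be faster than β-hydride loss toward C17 or attack on the C13=C14 alkene, so the alkene lands only between C7 and C8 and no third ring forms. The closest known reaction types are the Cp2TiCl-mediated cyclization of epoxypolyprenes (which ends in an exocyclic alkene) and radical addition–fragmentation at allylic sulfones. C3 keeps the epoxide configuration because its C–O bond is never broken; C5, C10 and C9 follow from the chair–chair array with the C3–O–Ti group equatorial and both (E)-alkenes, which should give the trans ring fusion with H5 and H9 anti to the C10 methyl. Both C7 epimers of 12 converge because C7 becomes sp2. The step needs each 6-endo closure to outrun capture of the radical by Cp2TiCl, which slow addition of the reagent at high dilution is meant to secure, and it needs the expelled PhSO2 radical to be removed, which the excess Cp2TiCl does by reduction to sulfinate.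

Step 10
Reactants: 13 (3R,5S,9R,10S)-3-hydroxylabda-7,13E-dien-15-yl (3S)-3-methylpentanoate
Product: 14 (5S,9R,10S)-3-oxolabda-7,13E-dien-15-yl (3S)-3-methylpentanoate
Conditions: Dess–Martin periodinane (1.3 equiv), pyridine, CH2Cl2, 0 °C to rt
Reagents that add atoms: none
Why: Dess–Martin oxidation of the equatorial secondary alcohol removes the C3 stereocenter so that it can be reset; alkenes and esters are inert.

Step 11
Reactants: 14 (5S,9R,10S)-3-oxolabda-7,13E-dien-15-yl (3S)-3-methylpentanoate
Product: 15 (3S,5S,9R,10S)-3-hydroxylabda-7,13E-dien-15-yl (3S)-3-methylpentanoate (3-OH axial, cis to H5)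
Conditions: LiBH(s-Bu)3 (L-Selectride, 1.2 equiv), THF, −78 °C; then H2O
Reagents that add atoms: none
Why: The bulky hydride cannot approach along the axial trajectory (1,3-diaxial hydrogens at C1 and C5) and adds along the equatorial one, which by substrate control should give the axial (3S) alcohol, as is general for 4,4-dimethyl-3-oxo-trans-decalins; the esters survive at −78 °C.

Step 12
Reactants: 15 (3S,5S,9R,10S)-3-hydroxylabda-7,13E-dien-15-yl (3S)-3-methylpentanoate
Product: 16 3-oxo-3-{[(3S,5S,9R,10S)-15-{[(3S)-3-methylpentanoyl]oxy}labda-7,13E-dien-3-yl]oxy}propanoic acid (target)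
Conditions: Meldrum's acid (1.5 equiv), toluene, 100 °C
Reagents that add atoms: Meldrum's acid (2,2-dimethyl-1,3-dioxane-4,6-dione), CC1(C)OC(=O)CC(=O)O1
Why: Thermal ring-opening of Meldrum's acid by the alcohol (through the acyl ketene or by direct addition) with loss of acetone gives the malonic half-ester in one step without a protecting group; the C3–O bond is not touched, so the configuration is kept.

Compound list
1 | geraniol, (2E)-3,7-dimethylocta-2,6-dien-1-ol | CC(C)=CCC/C(C)=C/CO | starting material
2 | (3S)-3-methylpentanoic acid | CC[C@H](C)CC(=O)O | starting material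
3 | geranyl (3S)-3-methylpentanoate | CC[C@H](C)CC(=O)OC/C=C(\C)CCC=C(C)C | intermediate
4 | (2E,6E)-8-hydroxy-3,7-dimethylocta-2,6-dien-1-yl (3S)-3-methylpentanoate | CC[C@H](C)CC(=O)OC/C=C(\C)CC/C=C(\C)CO | intermediate
5 | (2E,6E)-8-bromo-3,7-dimethylocta-2,6-dien-1-yl (3S)-3-methylpentanoate | CC[C@H](C)CC(=O)OC/C=C(\C)CC/C=C(\C)CBr | intermediate
6 | (2E,6E)-3,7-dimethyl-8-(phenylsulfonyl)octa-2,6-dien-1-yl (3S)-3-methylpentanoate | CC[C@H](C)CC(=O)OC/C=C(\C)CC/C=C(\C)CS(=O)(=O)c1ccccc1 | intermediate
7 | geranyl acetate | CC(=O)OC/C=C(\C)CCC=C(C)C | starting material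
8 | (2E)-5-[(2R)-3,3-dimethyloxiran-2-yl]-3-methylpent-2-en-1-yl acetate | CC(=O)OC/C=C(\C)CC[C@H]1OC1(C)C | intermediate
9 | (2E)-5-[(2R)-3,3-dimethyloxiran-2-yl]-3-methylpent-2-en-1-ol | OC/C=C(\C)CC[C@H]1OC1(C)C | intermediate
10 | (2E)-5-[(2R)-3,3-dimethyloxiran-2-yl]-3-methylpent-2-en-1-yl methanesulfonate | CS(=O)(=O)OC/C=C(\C)CC[C@H]1OC1(C)C | intermediate (not isolated)
11 | (3R)-3-[(3E)-5-bromo-3-methylpent-3-en-1-yl]-2,2-dimethyloxirane | BrC/C=C(\C)CC[C@H]1OC1(C)C | intermediate
12 | (2E,6E,10E)-13-[(2R)-3,3-dimethyloxiran-2-yl]-3,7,11-trimethyl-8-(phenylsulfonyl)trideca-2,6,10-trien-1-yl (3S)-3-methylpentanoate, both epimers at the sulfonyl carbon | CC[C@H](C)CC(=O)OC/C=C(\C)CC/C=C(\C)C(C/C=C(\C)CC[C@H]1OC1(C)C)S(=O)(=O)c1ccccc1 | intermediate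
13 | (3R,5S,9R,10S)-3-hydroxylabda-7,13E-dien-15-yl (3S)-3-methylpentanoate | CC[C@H](C)CC(=O)OC/C=C(\C)CC[C@@H]1C(C)=CC[C@@H]2C(C)(C)[C@H](O)CC[C@@]12C | intermediate
14 | (5S,9R,10S)-3-oxolabda-7,13E-dien-15-yl (3S)-3-methylpentanoate | CC[C@H](C)CC(=O)OC/C=C(\C)CC[C@@H]1C(C)=CC[C@@H]2C(C)(C)C(=O)CC[C@@]12C | intermediate
15 | (3S,5S,9R,10S)-3-hydroxylabda-7,13E-dien-15-yl (3S)-3-methylpentanoate | CC[C@H](C)CC(=O)OC/C=C(\C)CC[C@@H]1C(C)=CC[C@@H]2C(C)(C)[C@@H](O)CC[C@@]12C | intermediate
16 | 3-oxo-3-{[(3S,5S,9R,10S)-15-{[(3S)-3-methylpentanoyl]oxy}labda-7,13E-dien-3-yl]oxy}propanoic acid | CC[C@H](C)CC(=O)OC/C=C(\C)CC[C@@H]1C(C)=CC[C@@H]2C(C)(C)[C@@H](OC(=O)CC(=O)O)CC[C@@]12C | target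

Total step count: 12. Longest linear sequence: 9 steps (steps 1–4 and 8–12, from geraniol).

Steps most likely to fail

Step 9. What may go wrong: capture of the C10 or C8 radical by Cp2TiCl before ring B closes or before the sulfinate is lost, and side reactions of the expelled sulfonyl radical with the remaining alkenes. The fallback uses known chemistry only and sets out from 12. Methanolysis of the C15 ester (K2CO3, MeOH) gives the hydroxy sulfone F1, so that no allylic ester is exposed to the palladium catalyst. Hydride desulfonylation (PdCl2(dppp) cat., LiBHEt3, THF, 0 °C), which keeps the alkene in place, gives (R)-epoxygeranylgeraniol F2; the hindered trisubstituted epoxide is expected to survive the short exposure. Re-esterification with 2 (DCC, DMAP) gives the sulfone-free epoxy ester F3. The established Cp2TiCl cyclization of such epoxypolyprenes (Cp2TiCl2, Mn, THF) then closes ring A and ring B and ends in the exocyclic C8=C17 alkene F4. Hydrogen-atom-transfer isomerization (Co(salen)Cl cat., PhSiH3, benzene, rt) moves that alkene into ring B to C7=C8, and the route is rejoined at 13.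

Step 8. What may go wrong: acyl transfer from the C15 ester to the sulfonyl carbanion, ester enolization, or SN2′ attack on 11. The fallback sets out from 6. K2CO3 in MeOH removes the acyl group and gives the sulfonyl alcohol F5. Its dianion (n-BuLi, 2.1 equiv, THF/DMPU, −78 °C) is alkylated on carbon by 11 to give the hydroxy sulfone F1, the same compound as in the fallback for step 9. Esterification with 2 (DCC, DMAP) returns to 12.

Step 12. What may go wrong: slow acylation of the hindered axial C3 hydroxyl next to the gem-dimethyl carbon, with thermal decarboxylation of the half-ester competing. The fallback sets out from 15. DCC/DMAP coupling with 3-oxo-3-[2-(trimethylsilyl)ethoxy]propanoic acid gives the mixed malonate F6. Bu4NF in THF at 0 °C then cleaves only the silylethyl ester and returns to 16.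

Further compounds
F1 | step 9 | (2E,6E,10E)-13-[(2R)-3,3-dimethyloxiran-2-yl]-3,7,11-trimethyl-8-(phenylsulfonyl)trideca-2,6,10-trien-1-ol (both epimers at the sulfonyl carbon) | OC/C=C(\C)CC/C=C(\C)C(C/C=C(\C)CC[C@H]1OC1(C)C)S(=O)(=O)c1ccccc1
F2 | step 9 | (2E,6E,10E)-13-[(2R)-3,3-dimethyloxiran-2-yl]-3,7,11-trimethyltrideca-2,6,10-trien-1-ol | OC/C=C(\C)CC/C=C(\C)CC/C=C(\C)CC[C@H]1OC1(C)C
F3 | step 9 | (2E,6E,10E)-13-[(2R)-3,3-dimethyloxiran-2-yl]-3,7,11-trimethyltrideca-2,6,10-trien-1-yl (3S)-3-methylpentanoate | CC[C@H](C)CC(=O)OC/C=C(\C)CC/C=C(\C)CC/C=C(\C)CC[C@H]1OC1(C)C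
F4 | step 9 | (3R,5S,9R,10S)-3-hydroxylabda-8(17),13E-dien-15-yl (3S)-3-methylpentanoate | CC[C@H](C)CC(=O)OC/C=C(\C)CC[C@@H]1C(=C)CC[C@@H]2C(C)(C)[C@H](O)CC[C@@]12C
F5 | step 8 | (2E,6E)-3,7-dimethyl-8-(phenylsulfonyl)octa-2,6-dien-1-ol | OC/C=C(\C)CC/C=C(\C)CS(=O)(=O)c1ccccc1
F6 | step 12 | (3S,5S,9R,10S)-15-{[(3S)-3-methylpentanoyl]oxy}labda-7,13E-dien-3-yl 2-(trimethylsilyl)ethyl malonate | CC[C@H](C)CC(=O)OC/C=C(\C)CC[C@@H]1C(C)=CC[C@@H]2C(C)(C)[C@@H](OC(=O)CC(=O)OCC[Si](C)(C)C)CC[C@@]12C
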